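A direct plan would build ring B first and close ring C last at C4–C4a.
Its side chain would come from a chiral hydroxy ester by silylation, reduction, oxidation to aldehyde A1 and methylenation to alkene A2, which a B-alkyl Suzuki coupling would join to a brominated, prenylated hydroxybenzoate.
The benzoate would be extended with methoxyacetate, turned into enol triflate A3, substituted with phenol A4, saponified to acid A5 and cyclised by Friedel–Crafts acylation, before desilylation and deallylation.
Weak point 1, the run-up to A2: four steps (protection, reduction, oxidation, olefination) would build one C=C bond and pass through the α-methyl aldehyde A1, which can epimerise.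
Weak point 2, the enol triflate formation, vinylic substitution, saponification and Friedel–Crafts closure: four consecutive steps on the most advanced material, whose ring closure relies on an alkene geometry that nothing secures and exposes a prenyl group, three allyl ethers and a silyl ether to an acidic acylating medium.
Weak point 3, the conversion of a benzoate into phenol A4 (allylation, reduction, oxidation, Dakin oxidation) and the three allyl ethers that are put on and taken off: steps that build no bond of the skeleton.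

**Retrosynthetic overview**
1. Key disconnection: the C2–C1′ bond between ring C and ring B. C2–H of 3-methoxychromone 10 is the only C–H of the pyranone ring, lying between O1 and the methoxy-bearing C3; it is zincated and coupled (Negishi) with the complete ring B bromide 20.
2. Ring order: ring A (from 2-methoxyresorcinol), then ring C closed on ring A alone at O1–C2 by a one-carbon condensation before any sensitive group exists, then ring B attached last.
3. Ring A: the mirror plane of 2 and a sterically controlled C–H borylation/oxidation para to the methoxy group give phenol 4, whose single free hydroxyl becomes O1. Only the 6-methoxy chromone can therefore form, and no redox stretch is needed.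
4. Ring B: both side chains are ortho to the 4′-hydroxyl, so both enter through the phenoxide: C-prenylation, then a Mannich base that gives an o-quinone methide, to which the Grignard reagent from commercial (2R)-3-bromo-2-methylpropan-1-ol adds. The stereocentre is bought and is never next to a carbonyl.
5. There is no enol triflate, no geometry-dependent or acid-mediated ring closure on advanced material and no allyl ether; one step removes all four protecting groups.

Key step: step 11

Starting materials taken as commercial: 1, 6, 11 and 13. Remark: the descriptor of the methyl-bearing carbon changes from R (11, 12, 17) to S (19 onward) only because the CIP priorities change; none of its bonds is made or broken.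

**Ring A and ring C (chromone 10)**

Step 1
Reactants: 1 2-methoxybenzene-1,3-diol
Product: 2 2-methoxy-1,3-bis(methoxymethoxy)benzene
Conditions: NaH (2.4 equiv), DMF, 0 °C; MeOCH2Cl (2.4 equiv), 0 °C to rt
Reagents that add atoms: chloromethyl methyl ether, COCCl
Why: Williamson-type O-alkylation of both phenoxides gives the bis-acetal, which keeps the mirror plane of the ring and should withstand the organometallic steps that follow.

Step 2
Reactants: 2 2-methoxy-1,3-bis(methoxymethoxy)benzene
Product: 4 4-methoxy-3,5-bis(methoxymethoxy)phenol, via arylboronic ester 3 (not isolated)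
Conditions: [Ir(OMe)(cod)]2 (1.5 mol%), 4,4′-di-tert-butyl-2,2′-bipyridine (3 mol%), B2pin2 (1.0 equiv), THF, 80 °C; then 30% aq. H2O2, aq. NaHCO3, 0 °C to rt
Reagents that add atoms: hydrogen peroxide, OO (the boron of intermediate 3 comes from bis(pinacolato)diboron, CC1(C)OB(OC1(C)C)B1OC(C)(C)C(C)(C)O1)
Why: Iridium-catalysed aromatic C–H borylation is sterically controlled, so it should occur at C5, the only C–H of 2 without an ortho substituent, and oxidation of the C–B bond (1,2-shift of the aryl group from boron to oxygen) gives the phenol whose free hydroxyl, para to the methoxy group, is the future O1.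

Step 3
Reactants: 4 4-methoxy-3,5-bis(methoxymethoxy)phenol
Product: 5 2-iodo-4-methoxy-3,5-bis(methoxymethoxy)phenol
Conditions: N-iodosuccinimide (1.0 equiv), MeCN, −20 to 0 °C, dark
Reagents that add atoms: N-iodosuccinimide, O=C1CCC(=O)N1I
Why: Electrophilic aromatic iodination of the electron-rich phenol should occur ortho to the hydroxyl, the para position being blocked by the methoxy group and the two ortho positions being identical by symmetry, so one equivalent gives one mono-iodide.

Step 4
Reactants: 5 2-iodo-4-methoxy-3,5-bis(methoxymethoxy)phenol; 6 N,2-dimethoxy-N-methylacetamide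
Product: 8 1-[2-hydroxy-5-methoxy-4,6-bis(methoxymethoxy)phenyl]-2-methoxyethan-1-one, via lithiated phenoxide 7 (not isolated)
Conditions: NaH (1.05 equiv), THF, 0 °C; n-BuLi (1.1 equiv), −78 °C; 6 (1.5 equiv), −78 to 0 °C; aq. NH4Cl
Reagents that add atoms: none
Why: Iodine–lithium exchange on the pre-formed phenoxide and acylation of the aryllithium by the N-methoxy-N-methylamide (Weinreb ketone synthesis, stable chelated tetrahedral adduct) should stop at the ketone and, unlike a Friedel–Crafts or Hoesch acylation, uses no acid that would cleave the acetals.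

Step 5
Reactants: 8 1-[2-hydroxy-5-methoxy-4,6-bis(methoxymethoxy)phenyl]-2-methoxyethan-1-one
Product: 10 3,6-dimethoxy-5,7-bis(methoxymethoxy)-4H-chromen-4-one, via enaminone 9 (not isolated)
Conditions: Me2NCH(OMe)2 (3 equiv), toluene, 100 °C; then AcOH (2 equiv), 60 °C
Reagents that add atoms: N,N-dimethylformamide dimethyl acetal, COC(OC)N(C)C
Why: Condensation of the α-methylene group with the amide acetal gives enaminone 9, and addition–elimination of the only free hydroxyl at the enamine carbon with loss of dimethylamine (6-endo closure at O1–C2) forms ring C, so only the 5,6,7-oxygenated chromone can arise.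

**Ring B (bromide 20)**

Step 6
Reactants: 11 (2R)-3-bromo-2-methylpropan-1-ol
Product: 12 [(2R)-3-bromo-2-methylpropoxy](tert-butyl)dimethylsilane
Conditions: t-BuMe2SiCl (1.1 equiv), imidazole (2 equiv), CH2Cl2, 0 °C to rt
Reagents that add atoms: tert-butyl(chloro)dimethylsilane, CC(C)(C)[Si](C)(C)Cl
Why: Imidazole-promoted silylation of the primary alcohol leaves the stereocentre untouched and gives an ether that tolerates magnesium, sodium hydride and organozinc reagents.

Step 7
Reactants: 13 4-bromophenol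
Product: 14 4-bromo-2-(3-methylbut-2-en-1-yl)phenol
Conditions: NaH (1.0 equiv), toluene, 0 °C to rt; Me2C=CHCH2Br (1.0 equiv), rt
Reagents that add atoms: 1-bromo-3-methylbut-2-ene, CC(C)=CCBr
Why: C-alkylation of the tight sodium phenoxide ion pair in a non-polar solvent should favour the ortho carbon (the para carbon carries bromine) with SN2 attack at the primary allylic carbon, so the linear prenyl group is kept; this step, of modest selectivity, is placed on the cheapest material.

Step 8
Reactants: 14 4-bromo-2-(3-methylbut-2-en-1-yl)phenol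
Product: 15 4-bromo-2-[(dimethylamino)methyl]-6-(3-methylbut-2-en-1-yl)phenol
Conditions: Me2N=CH2+ I− (1.2 equiv), K2CO3 (1.5 equiv), CH2Cl2, rt
Reagents that add atoms: N,N-dimethylmethyleneiminium iodide, C=[N+](C)C.[I-]
Why: In this Mannich reaction the pre-formed iminium ion should attack the only free position ortho to the phenol oxygen, the other ortho carbon carrying the prenyl group and the para carbon bromine.

Step 9
Reactants: 15 4-bromo-2-[(dimethylamino)methyl]-6-(3-methylbut-2-en-1-yl)phenol; 12 [(2R)-3-bromo-2-methylpropoxy](tert-butyl)dimethylsilane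
Product: 19 4-bromo-2-[(3S)-4-[(tert-butyldimethylsilyl)oxy]-3-methylbutyl]-6-(3-methylbut-2-en-1-yl)phenol, via ammonium iodide 16 (not isolated), via Grignard reagent 17 (not isolated), via o-quinone methide 18 (not isolated)
Conditions: 15, MeI (3 equiv), THF, rt, then evaporate; MeMgCl (1.0 equiv), THF, −78 °C; 17 (1.5 equiv) [from 12, Mg, BrCH2CH2Br (cat.), THF, 45 °C], −78 °C to rt; aq. NH4Cl
Reagents that add atoms: none
Why: N-Methylation gives salt 16, whose magnesium phenoxide should expel trimethylamine (1,4-elimination) to o-quinone methide 18, and the primary alkyl Grignard reagent adds to its exocyclic methylene carbon (1,4-addition driven by rearomatisation) to form the benzylic C–C bond; the stereocentre is β to magnesium and takes no part.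

Step 10
Reactants: 19 4-bromo-2-[(3S)-4-[(tert-butyldimethylsilyl)oxy]-3-methylbutyl]-6-(3-methylbut-2-en-1-yl)phenol
Product: 20 {(2S)-4-[5-bromo-2-(methoxymethoxy)-3-(3-methylbut-2-en-1-yl)phenyl]-2-methylbutoxy}(tert-butyl)dimethylsilane
Conditions: NaH (1.3 equiv), THF/DMF, 0 °C; MeOCH2Cl (1.3 equiv), 0 °C to rt
Reagents that add atoms: chloromethyl methyl ether, COCCl
Why: Williamson-type O-alkylation of the hindered sodium phenoxide with the reactive chloromethyl ether removes the only acidic proton of ring B before the organozinc coupling.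

**Union and end game**

Step 11
Reactants: 10 3,6-dimethoxy-5,7-bis(methoxymethoxy)-4H-chromen-4-one; 20 {(2S)-4-[5-bromo-2-(methoxymethoxy)-3-(3-methylbut-2-en-1-yl)phenyl]-2-methylbutoxy}(tert-butyl)dimethylsilane
Product: 22 2-{3-[(3S)-4-[(tert-butyldimethylsilyl)oxy]-3-methylbutyl]-4-(methoxymethoxy)-5-(3-methylbut-2-en-1-yl)phenyl}-3,6-dimethoxy-5,7-bis(methoxymethoxy)-4H-chromen-4-one, via chromon-2-ylzinc chloride 21 (not isolated)
Conditions: 10 (1.3 equiv), (TMP)ZnCl·LiCl (1.4 equiv; TMP = 2,2,6,6-tetramethylpiperidide), THF, 25 °C; then 20 (1.0 equiv), Pd(OAc)2 (2 mol%), SPhos (2-dicyclohexylphosphino-2′,6′-dimethoxybiphenyl, 4 mol%), THF, 50 °C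
Reagents that add atoms: none
Why: The zinc amide should remove the C2 hydrogen of 10, the only C–H of the pyranone ring and the most acidic one of the molecule (an sp2 C–H bound to O1, next to the C3 methoxy oxygen and conjugated with the C4 carbonyl), to give zinc reagent 21; zerovalent palladium carrying SPhos then inserts into the C–Br bond of 20, and transmetallation from zinc and reductive elimination form the C2–C1′ bond. The closest known reaction type is the zincation of chromones at C2 with TMP-zinc amide bases followed by Negishi arylation to flavones. No ring is closed and no stereocentre is formed; the step joins the complete ring A/ring C bicycle to the complete ring B in one operation. The selectivity needed is C2–H over C8–H and over the acetal CH2 groups, which the much higher acidity of C2–H and the mildness of the zinc amide should secure, while the methoxy group at C3 excludes metallation there and the ring opening that would follow it. The covalent carbon–zinc bond tolerates the pyranone carbonyl, the acetals and the silyl ether, the prenyl alkene is inert to the catalyst, the bromine-bearing carbon of 20 has no ortho substituent, and the remote stereocentre is not touched.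

Step 12
Reactants: 22 2-{3-[(3S)-4-[(tert-butyldimethylsilyl)oxy]-3-methylbutyl]-4-(methoxymethoxy)-5-(3-methylbut-2-en-1-yl)phenyl}-3,6-dimethoxy-5,7-bis(methoxymethoxy)-4H-chromen-4-one
Product: 23 5,7-dihydroxy-2-{4-hydroxy-3-[(3S)-4-hydroxy-3-methylbutyl]-5-(3-methylbut-2-en-1-yl)phenyl}-3,6-dimethoxy-4H-chromen-4-one
Conditions: HCl (1.25 M in MeOH, excess), THF, 0 °C to rt
Reagents that add atoms: none
Why: Acid-catalysed methanolysis cleaves the three methoxymethyl acetals and the primary silyl ether in one operation, and dilute acid at or below room temperature should leave the trisubstituted prenyl alkene unprotonated and the two methyl ethers intact.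

**Compound list**

1 | 2-methoxybenzene-1,3-diol | COc1c(O)cccc1O | starting material
2 | 2-methoxy-1,3-bis(methoxymethoxy)benzene | COCOc1cccc(OCOC)c1OC | intermediate
3 | 2-[4-methoxy-3,5-bis(methoxymethoxy)phenyl]-4,4,5,5-tetramethyl-1,3,2-dioxaborolane | COCOc1cc(B2OC(C)(C)C(C)(C)O2)cc(OCOC)c1OC | intermediate
4 | 4-methoxy-3,5-bis(methoxymethoxy)phenol | COCOc1cc(O)cc(OCOC)c1OC | intermediate
5 | 2-iodo-4-methoxy-3,5-bis(methoxymethoxy)phenol | COCOc1cc(O)c(I)c(OCOC)c1OC | intermediate
6 | N,2-dimethoxy-N-methylacetamide | COCC(=O)N(C)OC | starting material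
7 | sodium 2-lithio-4-methoxy-3,5-bis(methoxymethoxy)phenolate | [Na+].[O-]c1cc(OCOC)c(OC)c(OCOC)c1[Li] | intermediate
8 | 1-[2-hydroxy-5-methoxy-4,6-bis(methoxymethoxy)phenyl]-2-methoxyethan-1-one | COCC(=O)c1c(O)cc(OCOC)c(OC)c1OCOC | intermediate
9 | 3-(dimethylamino)-1-[2-hydroxy-5-methoxy-4,6-bis(methoxymethoxy)phenyl]-2-methoxyprop-2-en-1-one | CN(C)C=C(OC)C(=O)c1c(O)cc(OCOC)c(OC)c1OCOC | intermediate
10 | 3,6-dimethoxy-5,7-bis(methoxymethoxy)-4H-chromen-4-one | COc1coc2cc(OCOC)c(OC)c(OCOC)c2c1=O | intermediate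
11 | (2R)-3-bromo-2-methylpropan-1-ol | BrC[C@H](C)CO | starting material
12 | [(2R)-3-bromo-2-methylpropoxy](tert-butyl)dimethylsilane | BrC[C@H](C)CO[Si](C)(C)C(C)(C)C | intermediate
13 | 4-bromophenol | Oc1ccc(Br)cc1 | starting material
14 | 4-bromo-2-(3-methylbut-2-en-1-yl)phenol | Oc1ccc(Br)cc1CC=C(C)C | intermediate
15 | 4-bromo-2-[(dimethylamino)methyl]-6-(3-methylbut-2-en-1-yl)phenol | CN(C)Cc1cc(Br)cc(CC=C(C)C)c1O | intermediate
16 | [5-bromo-2-hydroxy-3-(3-methylbut-2-en-1-yl)phenyl]-N,N,N-trimethylmethanaminium iodide | C[N+](C)(C)Cc1cc(Br)cc(CC=C(C)C)c1O.[I-] | intermediate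
17 | bromo{(2R)-3-[(tert-butyldimethylsilyl)oxy]-2-methylpropyl}magnesium | Br[Mg]C[C@H](C)CO[Si](C)(C)C(C)(C)C | intermediate
18 | 4-bromo-6-methylidene-2-(3-methylbut-2-en-1-yl)cyclohexa-2,4-dien-1-one | O=C1C(=C)C=C(Br)C=C1CC=C(C)C | intermediate
19 | 4-bromo-2-[(3S)-4-[(tert-butyldimethylsilyl)oxy]-3-methylbutyl]-6-(3-methylbut-2-en-1-yl)phenol | Oc1c(CC=C(C)C)cc(Br)cc1CC[C@H](C)CO[Si](C)(C)C(C)(C)C | intermediate
20 | {(2S)-4-[5-bromo-2-(methoxymethoxy)-3-(3-methylbut-2-en-1-yl)phenyl]-2-methylbutoxy}(tert-butyl)dimethylsilane | COCOc1c(CC=C(C)C)cc(Br)cc1CC[C@H](C)CO[Si](C)(C)C(C)(C)C | intermediate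
21 | chlorido[3,6-dimethoxy-5,7-bis(methoxymethoxy)-4-oxo-4H-chromen-2-yl]zinc, lithium chloride complex | COc1c([Zn]Cl)oc2cc(OCOC)c(OC)c(OCOC)c2c1=O.[Li+].[Cl-] | intermediate
22 | 2-{3-[(3S)-4-[(tert-butyldimethylsilyl)oxy]-3-methylbutyl]-4-(methoxymethoxy)-5-(3-methylbut-2-en-1-yl)phenyl}-3,6-dimethoxy-5,7-bis(methoxymethoxy)-4H-chromen-4-one | COc1c(OCOC)cc2oc(-c3cc(CC=C(C)C)c(OCOC)c(CC[C@H](C)CO[Si](C)(C)C(C)(C)C)c3)c(OC)c(=O)c2c1OCOC | intermediate
23 | 5,7-dihydroxy-2-{4-hydroxy-3-[(3S)-4-hydroxy-3-methylbutyl]-5-(3-methylbut-2-en-1-yl)phenyl}-3,6-dimethoxy-4H-chromen-4-one | COc1c(O)cc2oc(-c3cc(CC=C(C)C)c(O)c(CC[C@H](C)CO)c3)c(OC)c(=O)c2c1O | target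

**Step count**

Total: 12 steps. Longest linear sequence: 7 steps (steps 1 to 5, then 11 and 12).

**Steps most likely to fail**

Step 11. Zincation at C2 may be slow or incomplete, because the donor groups at C3 and C5 lower the acidity of C2–H. The coupling of the two electron-rich partners may also lag behind protodezincation and homocoupling. The fallback would set out from 20 and 8 and build ring C after the union by a Baker–Venkataraman sequence.
- Bromine–lithium exchange of 20 (n-BuLi, THF, −78 °C) would give {3-[(3S)-4-[(tert-butyldimethylsilyl)oxy]-3-methylbutyl]-4-(methoxymethoxy)-5-(3-methylbut-2-en-1-yl)phenyl}lithium F1.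
- Carboxylation with CO2 and cold acidification would give 3-[(3S)-4-[(tert-butyldimethylsilyl)oxy]-3-methylbutyl]-4-(methoxymethoxy)-5-(3-methylbut-2-en-1-yl)benzoic acid F2.
- Carbodiimide/4-(dimethylamino)pyridine esterification of the free hydroxyl of 8 would give 4-methoxy-2-(methoxyacetyl)-3,5-bis(methoxymethoxy)phenyl 3-[(3S)-4-[(tert-butyldimethylsilyl)oxy]-3-methylbutyl]-4-(methoxymethoxy)-5-(3-methylbut-2-en-1-yl)benzoate F3.
- LiN(SiMe3)2 (THF, −78 to 0 °C) would trigger the acyl shift to 1-{3-[(3S)-4-[(tert-butyldimethylsilyl)oxy]-3-methylbutyl]-4-(methoxymethoxy)-5-(3-methylbut-2-en-1-yl)phenyl}-3-[2-hydroxy-5-methoxy-4,6-bis(methoxymethoxy)phenyl]-2-methoxypropane-1,3-dione F4.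
- Buffered cyclodehydration of F4 (NaOAc, AcOH, 60 °C), in which only one hydroxyl is free, would close ring C at O1–C2 and come back to the route at 22.

Step 9. The o-quinone methide may oligomerise faster than the Grignard reagent adds, or the ammonium phenoxide may not eliminate cleanly. The fallback would replace the transient electrophile by a stable benzylic bromide, set out from 14 and reagent 17, and come back at 20.
- Magnesium-mediated ortho-formylation of 14 (MgCl2, Et3N, paraformaldehyde, MeCN, reflux) would give 5-bromo-2-hydroxy-3-(3-methylbut-2-en-1-yl)benzaldehyde F5.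
- NaH and MeOCH2Cl would give 5-bromo-2-(methoxymethoxy)-3-(3-methylbut-2-en-1-yl)benzaldehyde F6.
- NaBH4 would give [5-bromo-2-(methoxymethoxy)-3-(3-methylbut-2-en-1-yl)phenyl]methanol F7.
- An Appel reaction (CBr4, PPh3) would give 5-bromo-1-(bromomethyl)-2-(methoxymethoxy)-3-(3-methylbut-2-en-1-yl)benzene F8.
- Copper-catalysed coupling of F8 with 17 (Li2CuCl4, THF, −20 °C) would form the same benzylic C–C bond and give 20 directly.

Step 12. The acid may protonate the prenyl alkene, which would lead to cyclisation onto the neighbouring 4′-hydroxyl or to addition of methanol or chloride. The fallback would move all acid treatment to a stage without the alkene and end with fluoride; it would set out from 10 and 19 and come back at 23.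
- Methanolic HCl on 10 would give 5,7-dihydroxy-3,6-dimethoxy-4H-chromen-4-one F9.
- t-BuMe2SiCl and imidazole (DMF) would give 5,7-bis[(tert-butyldimethylsilyl)oxy]-3,6-dimethoxy-4H-chromen-4-one F10.
- The same silylation of 19 would give {4-bromo-2-[(3S)-4-[(tert-butyldimethylsilyl)oxy]-3-methylbutyl]-6-(3-methylbut-2-en-1-yl)phenoxy}(tert-butyl)dimethylsilane F11.
- Zincation of F10 as in step 11 would give chlorido{5,7-bis[(tert-butyldimethylsilyl)oxy]-3,6-dimethoxy-4-oxo-4H-chromen-2-yl}zinc F12.
- Negishi coupling of F12 with F11 would give 5,7-bis[(tert-butyldimethylsilyl)oxy]-2-{4-[(tert-butyldimethylsilyl)oxy]-3-[(3S)-4-[(tert-butyldimethylsilyl)oxy]-3-methylbutyl]-5-(3-methylbut-2-en-1-yl)phenyl}-3,6-dimethoxy-4H-chromen-4-one F13.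
- Et3N·3HF (THF, rt) would release 23.

**Further compounds**

F1 | step 11 | {3-[(3S)-4-[(tert-butyldimethylsilyl)oxy]-3-methylbutyl]-4-(methoxymethoxy)-5-(3-methylbut-2-en-1-yl)phenyl}lithium | [Li]c1cc(CC=C(C)C)c(OCOC)c(CC[C@H](C)CO[Si](C)(C)C(C)(C)C)c1
F2 | step 11 | 3-[(3S)-4-[(tert-butyldimethylsilyl)oxy]-3-methylbutyl]-4-(methoxymethoxy)-5-(3-methylbut-2-en-1-yl)benzoic acid | OC(=O)c1cc(CC=C(C)C)c(OCOC)c(CC[C@H](C)CO[Si](C)(C)C(C)(C)C)c1
F3 | step 11 | 4-methoxy-2-(methoxyacetyl)-3,5-bis(methoxymethoxy)phenyl 3-[(3S)-4-[(tert-butyldimethylsilyl)oxy]-3-methylbutyl]-4-(methoxymethoxy)-5-(3-methylbut-2-en-1-yl)benzoate | COCC(=O)c1c(OC(=O)c2cc(CC=C(C)C)c(OCOC)c(CC[C@H](C)CO[Si](C)(C)C(C)(C)C)c2)cc(OCOC)c(OC)c1OCOC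
F4 | step 11 | 1-{3-[(3S)-4-[(tert-butyldimethylsilyl)oxy]-3-methylbutyl]-4-(methoxymethoxy)-5-(3-methylbut-2-en-1-yl)phenyl}-3-[2-hydroxy-5-methoxy-4,6-bis(methoxymethoxy)phenyl]-2-methoxypropane-1,3-dione (both C2 epimers) | COC(C(=O)c1c(O)cc(OCOC)c(OC)c1OCOC)C(=O)c1cc(CC=C(C)C)c(OCOC)c(CC[C@H](C)CO[Si](C)(C)C(C)(C)C)c1
F5 | step 9 | 5-bromo-2-hydroxy-3-(3-methylbut-2-en-1-yl)benzaldehyde | O=Cc1cc(Br)cc(CC=C(C)C)c1O
F6 | step 9 | 5-bromo-2-(methoxymethoxy)-3-(3-methylbut-2-en-1-yl)benzaldehyde | O=Cc1cc(Br)cc(CC=C(C)C)c1OCOC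
F7 | step 9 | [5-bromo-2-(methoxymethoxy)-3-(3-methylbut-2-en-1-yl)phenyl]methanol | OCc1cc(Br)cc(CC=C(C)C)c1OCOC
F8 | step 9 | 5-bromo-1-(bromomethyl)-2-(methoxymethoxy)-3-(3-methylbut-2-en-1-yl)benzene | BrCc1cc(Br)cc(CC=C(C)C)c1OCOC
F9 | step 12 | 5,7-dihydroxy-3,6-dimethoxy-4H-chromen-4-one | COc1coc2cc(O)c(OC)c(O)c2c1=O
F10 | step 12 | 5,7-bis[(tert-butyldimethylsilyl)oxy]-3,6-dimethoxy-4H-chromen-4-one | COc1coc2cc(O[Si](C)(C)C(C)(C)C)c(OC)c(O[Si](C)(C)C(C)(C)C)c2c1=O
F11 | step 12 | {4-bromo-2-[(3S)-4-[(tert-butyldimethylsilyl)oxy]-3-methylbutyl]-6-(3-methylbut-2-en-1-yl)phenoxy}(tert-butyl)dimethylsilane | CC(C)(C)[Si](C)(C)Oc1c(CC=C(C)C)cc(Br)cc1CC[C@H](C)CO[Si](C)(C)C(C)(C)C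
F12 | step 12 | chlorido{5,7-bis[(tert-butyldimethylsilyl)oxy]-3,6-dimethoxy-4-oxo-4H-chromen-2-yl}zinc, lithium chloride complex | COc1c([Zn]Cl)oc2cc(O[Si](C)(C)C(C)(C)C)c(OC)c(O[Si](C)(C)C(C)(C)C)c2c1=O.[Li+].[Cl-]
F13 | step 12 | 5,7-bis[(tert-butyldimethylsilyl)oxy]-2-{4-[(tert-butyldimethylsilyl)oxy]-3-[(3S)-4-[(tert-butyldimethylsilyl)oxy]-3-methylbutyl]-5-(3-methylbut-2-en-1-yl)phenyl}-3,6-dimethoxy-4H-chromen-4-one | COc1c(O[Si](C)(C)C(C)(C)C)cc2oc(-c3cc(CC=C(C)C)c(O[Si](C)(C)C(C)(C)C)c(CC[C@H](C)CO[Si](C)(C)C(C)(C)C)c3)c(OC)c(=O)c2c1O[Si](C)(C)C(C)(C)C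
A1 | direct plan | (2R)-3-[(tert-butyldiphenylsilyl)oxy]-2-methylpropanal | O=C[C@H](C)CO[Si](c1ccccc1)(c1ccccc1)C(C)(C)C
A2 | direct plan | tert-butyl{[(2S)-2-methylbut-3-en-1-yl]oxy}diphenylsilane | C=C[C@H](C)CO[Si](c1ccccc1)(c1ccccc1)C(C)(C)C
A3 | direct plan | methyl (2E)-3-{4-(allyloxy)-3-[(3S)-4-[(tert-butyldiphenylsilyl)oxy]-3-methylbutyl]-5-(3-methylbut-2-en-1-yl)phenyl}-2-methoxy-3-{[(trifluoromethyl)sulfonyl]oxy}prop-2-enoate | COC(=O)/C(OC)=C(\OS(=O)(=O)C(F)(F)F)c1cc(CC=C(C)C)c(OCC=C)c(CC[C@H](C)CO[Si](c2ccccc2)(c2ccccc2)C(C)(C)C)c1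
A4 | direct plan | 4-methoxy-3,5-bis(prop-2-en-1-yloxy)phenol | Oc1cc(OCC=C)c(OC)c(OCC=C)c1
A5 | direct plan | (2E)-3-[3,5-bis(allyloxy)-4-methoxyphenoxy]-3-{4-(allyloxy)-3-[(3S)-4-[(tert-butyldiphenylsilyl)oxy]-3-methylbutyl]-5-(3-methylbut-2-en-1-yl)phenyl}-2-methoxyprop-2-enoic acid | OC(=O)/C(OC)=C(\Oc1cc(OCC=C)c(OC)c(OCC=C)c1)c1cc(CC=C(C)C)c(OCC=C)c(CC[C@H](C)CO[Si](c2ccccc2)(c2ccccc2)C(C)(C)C)c1
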